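(Readings and results were generated by integration from invented constants; noise was put on by code.)

The meeting had one question: in the flask, what share of isomer of the product A plus target is isomer of the product A, at 12 s and at 20 min?

| flask | substrate | remark | time |
|---|---|---|---|
| spring | 0.035 M | run made earlier |  |
| flask | 0.069 M |  | 20 min |

spring run (percent of the substrate charged)

| time / min | isomer of the product A / % | target / % |
|---|---|---|
| 0.333 | 0.1 | 2.7 |
| 1.00 | 0.9 | 5.7 |
| 1.50 | 1.5 | 6.5 |
| 2.50 | 2.0 | 6.6 |
| 4.00 | 3.2 | 7.4 |
| 5.00 | 3.4 | 8.2 |
| 6.00 | 4.5 | 8.0 |

(readings scatter by 0.3 percentage points)

1. share of isomer of the product A in isomer of the product A plus target at 12 s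
2. share of isomer of the product A in isomer of the product A plus target at 20 min



The first member took the spring run from 2.50 min to 6.00 min, where target changes slowly. She proposed the hand-on rate, the rise of [isomer of the product A] per minute divided by the mean [target], read off these scattered readings as 0.0978 /min, an apparent first-order constant. She argued that it carries over to the flask, charged at twice the spring's substrate, if the steps are first-order; the second member replied that one run cannot show this. She reckoned that while target rises in proportion to time, the ratio of isomer of the product A to target is half the hand-on rate times the time, and that with target steady it is the rate times the time. The second member wrote the substrate balance: at 6.00 min in the spring run, target and isomer of the product A held 12.5% of the charge, and the other 87.5% was not read, so the readings do not show in what form it stood. He warned that the readings stop at 6.00 min and that the reckoning counts no loss of isomer of the product A. My own reckoning for the flask stands at 0.969% at 12 s and 66.2% at 20 min.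

The forecast gave 6% (1% to 11%) and 64% (50% to 78%), above my early figure and below my late one, noting: "Doubling the concentration adds uncertainty".

The flask gives 1.94% at 12 s, more than my figure, and 48.5% at 20 min, less than my figure.

    substrate ⇌ dormant form (K = 2.30, k = 0.0198 /s)
    isomer of the product B ⇌ substrate (k = 7.43 × 10⁻⁴ /s)
    substrate → decomposition product (k = 6.60 × 10⁻⁶ /s)
    target ⇌ isomer of the product A (K = 1.10, k = 0.00251 /s)
    isomer of the product A ⇌ isomer of the product B (K = 0.351, k = 0.00331 /s)
    substrate ⇌ target (K = 0.457, k = 0.00177 /s)

Between 10.0 min and 20.0 min the flask's hand-on rate is 0.0314 /min, lower than the 0.0978 /min read from the spring run between 2.50 min and 6.00 min. The half-life of isomer of the product A by its forward conversion into isomer of the product B, 3.5 min, is shorter than the 4.6 min of target by its forward conversion into isomer of the product A, and short against 20 min. In the neighbour flask at 0.28 M, the hand-on rate, taken as the same first-order constant, gives 0.969% and 66.2% again. The computed neighbour flask gives 1.94% and 48.5%.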